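## Analysis of the target

Target 17 (C25H38O4) is a bicyclic sesterterpenoid. In sesterterpene numbering, ring A is C1–C5/C10 and ring B is C5–C10. The chain runs C11–C16 with the hydroxymethyl carbon C24 on C13, and the butenolide (ring D) is C17 (beta-carbon), C18, C19 (C=O), O and C25 (OCH2).

Rings A and B form an octalin. It has a gem-dimethyl C4, a quaternary C10 (S) with the angular methyl, a ring-fusion C5–H (S) anti to that methyl, and a tetrasubstituted C8=C9 alkene whose C9 carries the chain.

The third stereocentre, carbinol C16 (R), lies between C15 and C17 and is seven bonds from C10. The C5/C10 pair and C16 are therefore independent stereochemical domains, and no substrate relay between them is possible.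

The C13=C14 alkene is Z, with C24 and C15 on the same side. The two substituents on C13 (CH2OH and CH2CH2R) are nearly equal in size, so an acyclic olefination has little to discriminate.

The feature the route exploits is the array O–C24–C13=C14–C15–C16–O. This is a 1,5-diol held cis across the alkene, the ring-opened and fully reduced form of a 5,6-dihydro-2H-pyran-2-one built from O16, C24, C13, C14, C15 and C16 (latent ring C below).

The sensitive groups are:
- the butenolide (hydride, base, nucleophiles);
- the C16 carbinol (ionisation while an electron-rich heteroarene is attached);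
- the electron-rich C8=C9 alkene (acid, electrophilic oxidants);
- the allylic C24 alcohol.

The difficulty is economy rather than strain. A C16 terpene half and a C9 polar half must be joined while an isolated stereocentre and a trisubstituted alkene geometry are controlled. This should be done without protecting groups, and the butenolide may appear only after the last strong hydride.

## Retrosynthetic reasoning

**Ring D (17 to 15 to 13).** The butenolide is traced back through the gamma-hydroxybutenolide 15 to the 3-substituted furan of 13. The bonds removed are the C19=O and C25–OH oxygens that a photooxygenation (through 14) adds. The C25–H that a mild hydride installs (through 16) is removed as well. A furan tolerates hydride, base and copper catalysis, whereas the butenolide would not survive the opening of ring C. This choice also means that C16–C19 and C25 arrive together as commercial 9.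

**Latent ring C (13 to 11).** O16 is reconnected to C24 at the carboxyl oxidation level, which turns the acyclic Z-diol into lactone 11. The gain is that a six-membered ring can only hold the C13=C14 alkene with C24 and C15 cis. Geometry thus stops being a selectivity question. The forward reaction is an exhaustive 1,2-reduction through lactol 12.

**Key disconnection (11 to 8 + 9).** Ring C is cut at C15–C16 and at O16–C24, a formal retro-hetero-Diels–Alder. This removes the C16 stereocentre, the alkene geometry and the fragment union in a single stroke. It leaves a C20 ester 8 whose only side-chain stereocentre (C13) is irrelevant, plus the C5 aldehyde 9. The forward step must add the gamma-carbon of the dienolate of 8 to one face of 9 and let the resulting alkoxide 10 close the lactone.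

**C12–C13 (8 to 7 to 4 + 5).** The branched ester is cut between C12 and C13. The four carbons C13, C14, C15 and C24 come from crotonic acid 5 through its dienediolate 6, which alkylates at its alpha-carbon. The cut is placed here because the electrophile 4 is then a simple primary iodide and no alkene geometry is at stake.

**Rings A and B (4 to 3 to 2 to 1).** Iodide 4 contains C1–C12 and all four methyl groups. All of these are present in (+)-sclareolide 1, with C5 and C10 already in the required absolute configuration. Only the C8–O bond has to be cleaved with loss of H9, which creates the C8=C9 alkene and erases the two stereocentres of 1 that the target lacks.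

## Alternatives that were turned down

**Alternative 1:** the textbook route, which cuts C13=C14 by a Z-selective phosphonate olefination with C16 set beforehand.
- *Forward sequence.* Iodide 4 would alkylate a bis(trifluoroethyl) phosphonoacetate to give phosphonate A1. Aldehyde A2 would come from 9 by an asymmetric acetate aldol addition, silylation and partial reduction. A Still–Gennari olefination would then give enoate A3, followed by reduction, desilylation and the same furan end game.
- *Why it was turned down.* The Z preference of such reagents rests on fast, irreversible addition and elimination. It weakens when the phosphonate carbon carries a long alkyl branch, and nothing downstream corrects a geometric leak, because both ester isomers are carried on alike. A2 is a beta-silyloxy aldehyde that can lose silanolate by E1cB under the basic conditions. The union, the alkene and C16 are handled in three separate operations, one protecting group is needed, and the count rises by about five steps.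

**Alternative 2:** a biomimetic cut of C4–C5 and C9–C10.
- *Forward sequence.* Homofarnesyl iodide A4 would be carried to the open-chain lactone A5 by the chemistry of steps 4 to 6. A chiral acid would then protonate the terminal isopropylidene group and close rings A and B in two 6-endo closures. The cascade would stop because C13=C14 is deactivated by the lactone carbonyl.
- *Why it was turned down.* The final C8 cation has three different sets of beta-hydrogens. The tetrasubstituted alkene would therefore need acid equilibration, which the furan and the ionisable C16–O bond cannot bear. Facial control in protonating an unanchored isopropylidene terminus, with no internal nucleophile to terminate the cascade, has weak mechanistic support. A4 costs as many steps as 4. The only stereocentres the cascade creates are the two that can be bought in 1.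

**Alternative 3:** a cut of C12–C13 by sp2–sp3 cross-coupling on a preformed ring C.
- *Forward sequence.* The unbranched lactone A6 would be made from 9 and iodinated at its alpha-carbon to A7. A7 would then be coupled with the B-alkyl borane A8 (from 4) under zerovalent palladium and base.
- *Why it was turned down.* The aqueous base of the coupling meets a lactone whose C15–H is vinylogously acidic and whose carboxylate is a leaving group on C16, so ring opening by E1cB threatens both the ring and the stereocentre. Electrophilic iodine must also spare an electron-rich furan. The stereocentre, the halide, the borane and the union each cost their own operation, where one annulation does the same work.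

Key step: step 6

Abbreviation used in names: Bic = (4aS,8aS)-2,5,5,8a-tetramethyl-3,4,4a,5,6,7,8,8a-octahydronaphthalen-1-yl, that is rings A and B with the C8=C9 alkene, bound through C9.

Assumption: the (R)-configured ligand is taken to expose the Re face of 9; if the sense of induction is the opposite, the equally available (S)-ligand is used and nothing else changes.

## Route

Step 1
Reactants: 1 (+)-sclareolide
Product: 2 methyl 2-Bic-acetate
Conditions: conc. H2SO4, MeOH, reflux
Reagents that add atoms: methanol (CO)
Why: Acid-catalysed lactone methanolysis with E1 loss of the tertiary C8 oxygen (Fischer esterification and dehydration); reversible protonation should equilibrate the alkene isomers toward the tetrasubstituted C8=C9 alkene. C5 and C10 are not touched, and the C8 and C9 stereocentres of 1 are erased on purpose.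

Step 2
Reactants: 2 methyl 2-Bic-acetate
Product: 3 2-Bic-ethanol
Conditions: LiAlH4, Et2O, 0 °C to rt; then H2O
Reagents that add atoms: none
Why: Standard LiAlH4 ester reduction, to which the isolated tetrasubstituted alkene is inert. The work-up is kept free of acid because protonation of C8=C9 would let the new hydroxyl close a tetrahydrofuran.

Step 3
Reactants: 3 2-Bic-ethanol
Product: 4 2-Bic-ethyl iodide
Conditions: I2, PPh3, imidazole, CH2Cl2, 0 °C to rt
Reagents that add atoms: iodine (II)
Why: Appel-type iodination (Garegg–Samuelsson conditions) by SN2 displacement at the primary C12. The buffered neutral medium avoids cationic participation of the C8=C9 alkene.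

Step 4
Reactants: 4 2-Bic-ethyl iodide; 5 (E)-but-2-enoic acid (crotonic acid)
Product: 7 2-(2-Bic-ethyl)but-3-enoic acid as a mixture of C13 epimers, via dilithium dienediolate 6 (not isolated)
Conditions: 5, LiN(iPr)2 (2.1 equiv), THF, -78 to 0 °C; then 4, DMPU, -78 °C to rt; aq. HCl
Reagents that add atoms: none
Why: Deconjugative alpha-alkylation of a lithium dienediolate, whose highest charge density lies on the alpha-carbon, forms C12–C13 and moves the alkene to C14=C15. The new C13 centre forms without control, which does not matter because step 6 erases it.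

Step 5
Reactants: 7 2-(2-Bic-ethyl)but-3-enoic acid
Product: 8 phenyl 2-(2-Bic-ethyl)but-3-enoate as a mixture of C13 epimers
Conditions: PhOH, DCC, DMAP (5 mol %), CH2Cl2, 0 °C
Reagents that add atoms: phenol (Oc1ccccc1)
Why: Steglich esterification. The aryl ester raises the acidity of C13–H and supplies the leaving group for ring closure in step 6, and the low DMAP loading and low temperature limit migration of the alkene into conjugation.

Step 6
Reactants: 8 phenyl 2-(2-Bic-ethyl)but-3-enoate; 9 furan-3-carbaldehyde
Product: 11 (6R)-6-(furan-3-yl)-3-(2-Bic-ethyl)-5,6-dihydro-2H-pyran-2-one, via open-chain Z-hydroxy ester 10 (not isolated)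
Conditions: [Cu(MeCN)4]PF6 (5 mol %), (R)-DTBM-SEGPHOS (6 mol %), 2-tert-butyl-1,1,3,3-tetramethylguanidine (20 mol %), THF, -20 °C
Reagents that add atoms: none
Why: Soft enolisation of 8 by the monovalent copper–bisphosphine complex and the guanidine base removes the doubly activated C13–H (allylic and alpha to an aryl ester), so both C13 epimers converge on one chiral copper dienolate. Its gamma-carbon C15 adds to the copper-bound aldehyde 9 in a closed transition state that only the s-cis dienolate can span, which forms C15–C16 and gives alkoxide 10 with C15 and the ester carbon C24 on the same side of the new C13=C14 bond. The alkoxide then attacks the phenyl ester in a 6-exo-trig acyl substitution that closes ring C, and the expelled phenoxide serves as the proton shuttle of the next turnover. The closest known reaction type is the copper-catalysed direct vinylogous aldol–lactonisation of beta,gamma-unsaturated esters with aromatic and heteroaromatic aldehydes, a formal hetero-Diels–Alder reaction. C16 is the only new stereocentre and is set by the ligand, which shields the Si face of 9 so that Re-face attack gives R; the decalin stereocentres lie seven or more bonds away, so this is pure catalyst control. Gamma- over alpha-selectivity is secured by the C12 branch, since alpha-attack would build a quaternary C13 and its aldolate reverts by retro-aldol, whereas lactonisation is irreversible. The Z geometry is doubly secured, because only the Z-alkoxide can cyclise and the ring then holds it. The C8=C9 alkene and the furan are inert to the mild base and the low temperature.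

Step 7
Reactants: 11 (6R)-6-(furan-3-yl)-3-(2-Bic-ethyl)-5,6-dihydro-2H-pyran-2-one
Product: 13 (2Z,5R)-5-(furan-3-yl)-2-(2-Bic-ethyl)pent-2-ene-1,5-diol, via lactol 12 (not isolated)
Conditions: iBu2AlH (4 equiv), CH2Cl2, -78 to 0 °C; aq. potassium sodium tartrate
Reagents that add atoms: none
Why: 1,2-Selective lactone reduction with iBu2AlH through lactol 12 opens ring C and releases the C24 and C16 hydroxyls with the ring-imposed Z geometry intact. The furan, C8=C9 and C16 are untouched, and the neutral work-up protects the furyl carbinol from ionisation.

Step 8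
Reactants: 13 (2Z,5R)-5-(furan-3-yl)-2-(2-Bic-ethyl)pent-2-ene-1,5-diol
Product: 15 5-hydroxy-4-[(1R,3Z)-1-hydroxy-4-(hydroxymethyl)-6-Bic-hex-3-en-1-yl]furan-2(5H)-one as a mixture of hemiacetal epimers, via furan endoperoxide 14 (not isolated)
Conditions: O2, visible light, rose bengal (cat.), iPr2NEt, CH2Cl2, -78 °C
Reagents that add atoms: dioxygen (O=O)
Why: [4+2] cycloaddition of singlet oxygen to the furan gives 14, and the hindered amine removes the less hindered bridgehead hydrogen remote from C16 (Kornblum–DeLaMare-type fragmentation). That carbon therefore becomes the C19 carbonyl and C25 the hemiacetal. At -78 °C the electron-rich furan should outrun the ene reaction of the hindered C8=C9 and the allylic-alcohol C13=C14 alkenes.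

Step 9
Reactants: 15 5-hydroxy-4-[(1R,3Z)-1-hydroxy-4-(hydroxymethyl)-6-Bic-hex-3-en-1-yl]furan-2(5H)-one
Product: 17 4-[(1R,3Z)-1-hydroxy-4-(hydroxymethyl)-6-Bic-hex-3-en-1-yl]furan-2(5H)-one (CNP0224983.2), via sodium hydroxy carboxylate 16 (not isolated)
Conditions: NaBH4, EtOH, 0 °C; then 1 M aq. HCl, 0 °C
Reagents that add atoms: none
Why: Compound 15 is a masked formyl acrylate, and borohydride reduces its aldehyde tautomer to 16, in which only the C25 hydroxyl is cis to the carboxylate and lactonises on acidification. The butenolide forms only after the hydride is spent, the hemiacetal centre disappears, and C5, C10, C16 and the Z alkene are unaffected.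

## Compound list

1 | (+)-sclareolide, (3aR,5aS,9aS,9bR)-3a,6,6,9a-tetramethyldecahydronaphtho[2,1-b]furan-2(1H)-one | C[C@]12CCCC([C@@H]1CC[C@@]3([C@@H]2CC(=O)O3)C)(C)C | starting material
2 | methyl 2-Bic-acetate | CC1=C(CC(=O)OC)[C@@]2(C)CCCC(C)(C)[C@@H]2CC1 | intermediate
3 | 2-Bic-ethanol | CC1=C(CCO)[C@@]2(C)CCCC(C)(C)[C@@H]2CC1 | intermediate
4 | 2-Bic-ethyl iodide | CC1=C(CCI)[C@@]2(C)CCCC(C)(C)[C@@H]2CC1 | intermediate
5 | (E)-but-2-enoic acid (crotonic acid) | C/C=C/C(=O)O | starting material
6 | dilithium buta-1,3-diene-1,1-diolate | C=CC=C([O-])[O-].[Li+].[Li+] | intermediate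
7 | 2-(2-Bic-ethyl)but-3-enoic acid, both C13 epimers | CC1=C(CCC(C=C)C(O)=O)[C@@]2(C)CCCC(C)(C)[C@@H]2CC1 | intermediate
8 | phenyl 2-(2-Bic-ethyl)but-3-enoate, both C13 epimers | CC1=C(CCC(C=C)C(=O)Oc3ccccc3)[C@@]2(C)CCCC(C)(C)[C@@H]2CC1 | intermediate
9 | furan-3-carbaldehyde | O=Cc1ccoc1 | starting material
10 | phenyl (2Z,5R)-5-(furan-3-yl)-5-hydroxy-2-(2-Bic-ethyl)pent-2-enoate, present as its copper alkoxide | CC1=C(CC/C(=C/C[C@@H](O)c3ccoc3)C(=O)Oc4ccccc4)[C@@]2(C)CCCC(C)(C)[C@@H]2CC1 | intermediate
11 | (6R)-6-(furan-3-yl)-3-(2-Bic-ethyl)-5,6-dihydro-2H-pyran-2-one | CC1=C(CCC3=CC[C@H](c4ccoc4)OC3=O)[C@@]2(C)CCCC(C)(C)[C@@H]2CC1 | intermediate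
12 | (6R)-6-(furan-3-yl)-3-(2-Bic-ethyl)-5,6-dihydro-2H-pyran-2-ol, present as its aluminium alkoxide | CC1=C(CCC3=CC[C@H](c4ccoc4)OC3O)[C@@]2(C)CCCC(C)(C)[C@@H]2CC1 | intermediate
13 | (2Z,5R)-5-(furan-3-yl)-2-(2-Bic-ethyl)pent-2-ene-1,5-diol | CC1=C(CC/C(=C/C[C@@H](O)c3ccoc3)CO)[C@@]2(C)CCCC(C)(C)[C@@H]2CC1 | intermediate
14 | (2Z,5R)-2-(2-Bic-ethyl)-5-(2,3,7-trioxabicyclo[2.2.1]hept-5-en-5-yl)pent-2-ene-1,5-diol, bridgehead epimers | CC1=C(CC/C(=C/C[C@@H](O)C3=CC4OOC3O4)CO)[C@@]2(C)CCCC(C)(C)[C@@H]2CC1 | intermediate
15 | 5-hydroxy-4-[(1R,3Z)-1-hydroxy-4-(hydroxymethyl)-6-Bic-hex-3-en-1-yl]furan-2(5H)-one, hemiacetal epimers | CC1=C(CC/C(=C/C[C@@H](O)C3=CC(=O)OC3O)CO)[C@@]2(C)CCCC(C)(C)[C@@H]2CC1 | intermediate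
16 | sodium (2E,4R,6Z)-4,8-dihydroxy-3-(hydroxymethyl)-7-(2-Bic-ethyl)octa-2,6-dienoate | CC1=C(CC/C(=C/C[C@@H](O)/C(CO)=C/C(=O)[O-])CO)[C@@]2(C)CCCC(C)(C)[C@@H]2CC1.[Na+] | intermediate
17 | 4-[(1R,3Z)-1-hydroxy-4-(hydroxymethyl)-6-Bic-hex-3-en-1-yl]furan-2(5H)-one (CNP0224983.2) | CC1=C(CC/C(=C/C[C@@H](O)C2=CC(=O)OC2)CO)[C@@]2(C)CCCC(C)(C)[C@@H]2CC1 | target

## Step count and least certain steps

Total step count: 9. Longest linear sequence: 9 steps (1 to 17). No protecting group is used.

**Step 6 (key step).**
- *What may go wrong.* The alpha-branch lowers the acidity of C13–H, so soft enolisation may be slow. Expulsion of aryloxide from the enolate could open an uncatalysed ketene pathway that erodes facial selectivity. Partial reaction through the s-trans dienolate would divert material into an adduct that cannot lactonise. Incomplete facial selectivity would be costly, because C16 epimers differ only at a centre remote from the decalin and would be hard to separate.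
- *Fallback.* Known chemistry closes ring C by metathesis instead of annulation. It sets out from 7 and 9 and returns to the route at 11. Aldehyde 9 is vinylated with Zn(CH=CH2)2 under a chiral amino alcohol ligand to (1R)-1-(furan-3-yl)prop-2-en-1-ol F1. DCC/DMAP esterification of 7 with it gives (1R)-1-(furan-3-yl)prop-2-en-1-yl 2-(2-Bic-ethyl)but-3-enoate F2. The second-generation Grubbs catalyst joins the two monosubstituted vinyl groups to (6R)-6-(furan-3-yl)-3-(2-Bic-ethyl)-3,6-dihydro-2H-pyran-2-one F3. Catalytic DBU then moves the C14=C15 alkene into conjugation, which gives 11 with the geometry again fixed by the ring.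

**Step 1.**
- *What may go wrong.* Equilibration among the alkene regioisomers may stay incomplete. Relactonisation may compete with ester formation, because both run through the same C8 cation.
- *Fallback.* It sets out from 1 and returns at 3, and it separates reduction from dehydration. LiAlH4 reduces 1 to (1R,2R,4aS,8aS)-1-(2-hydroxyethyl)-2,5,5,8a-tetramethyldecahydronaphthalen-2-ol F4. Ac2O/pyridine acetylates only the primary hydroxyl to 2-[(1R,2R,4aS,8aS)-2-hydroxy-2,5,5,8a-tetramethyldecahydronaphthalen-1-yl]ethyl acetate F5. PPh3/I2 in CH2Cl2 dehydrates the tertiary C8 alcohol toward the most substituted alkene to give 2-Bic-ethyl acetate F6. K2CO3 in MeOH then releases 3.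

**Step 4.**
- *What may go wrong.* The strongly basic dianion may cause E2 elimination of the iodide, whose C11 hydrogens are allylic. Some gamma-alkylation may also occur.
- *Fallback.* It sets out from 4 and returns at 7, and it uses a much less basic carbon nucleophile. The sodium dienolate of diethyl ethylidenemalonate (NaH, THF/DMF) is alkylated at its alpha-carbon by 4 to give diethyl 2-(2-Bic-ethyl)-2-vinylmalonate F7. Saponification with KOH and thermal decarboxylation then give 7.

**Step 8.**
- *What may go wrong.* The ene oxidation of the electron-rich C8=C9 alkene by singlet oxygen may compete. Regiocontrol in the base-induced collapse of the endoperoxide may be imperfect.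
- *Fallback.* It sets out from 9 and 8 and returns at 15, and it replaces base control by silicon control. Aldehyde 9 is protected in situ as its lithium morpholide adduct, lithiated with sec-BuLi at the free alpha-position remote from the formyl group, and silylated with Me3SiCl to 5-(trimethylsilyl)furan-3-carbaldehyde F8. The conditions of step 6 with 8 give (6R)-3-(2-Bic-ethyl)-6-[5-(trimethylsilyl)furan-3-yl]-5,6-dihydro-2H-pyran-2-one F9. The conditions of step 7 then give (2Z,5R)-2-(2-Bic-ethyl)-5-[5-(trimethylsilyl)furan-3-yl]pent-2-ene-1,5-diol F10. The silylfuran is the more reactive diene toward singlet oxygen. Silyl migration to the peroxide oxygen fixes the silicon-bearing carbon as the C19 carbonyl without any base, and aqueous work-up gives 15.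

## Further compounds

F1 | step 6 | (1R)-1-(furan-3-yl)prop-2-en-1-ol | C=C[C@@H](O)c1ccoc1
F2 | step 6 | (1R)-1-(furan-3-yl)prop-2-en-1-yl 2-(2-Bic-ethyl)but-3-enoate | CC1=C(CCC(C=C)C(=O)O[C@H](C=C)c3ccoc3)[C@@]2(C)CCCC(C)(C)[C@@H]2CC1
F3 | step 6 | (6R)-6-(furan-3-yl)-3-(2-Bic-ethyl)-3,6-dihydro-2H-pyran-2-one | CC1=C(CCC3C=C[C@H](c4ccoc4)OC3=O)[C@@]2(C)CCCC(C)(C)[C@@H]2CC1
F4 | step 1 | (1R,2R,4aS,8aS)-1-(2-hydroxyethyl)-2,5,5,8a-tetramethyldecahydronaphthalen-2-ol | C[C@]12CCCC([C@@H]1CC[C@@](O)([C@@H]2CCO)C)(C)C
F5 | step 1 | 2-[(1R,2R,4aS,8aS)-2-hydroxy-2,5,5,8a-tetramethyldecahydronaphthalen-1-yl]ethyl acetate | C[C@]12CCCC([C@@H]1CC[C@@](O)([C@@H]2CCOC(C)=O)C)(C)C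
F6 | step 1 | 2-Bic-ethyl acetate | CC1=C(CCOC(C)=O)[C@@]2(C)CCCC(C)(C)[C@@H]2CC1
F7 | step 4 | diethyl 2-(2-Bic-ethyl)-2-vinylmalonate | CC1=C(CCC(C=C)(C(=O)OCC)C(=O)OCC)[C@@]2(C)CCCC(C)(C)[C@@H]2CC1
F8 | step 8 | 5-(trimethylsilyl)furan-3-carbaldehyde | O=Cc1coc([Si](C)(C)C)c1
F9 | step 8 | (6R)-3-(2-Bic-ethyl)-6-[5-(trimethylsilyl)furan-3-yl]-5,6-dihydro-2H-pyran-2-one | CC1=C(CCC3=CC[C@H](c4coc([Si](C)(C)C)c4)OC3=O)[C@@]2(C)CCCC(C)(C)[C@@H]2CC1
F10 | step 8 | (2Z,5R)-2-(2-Bic-ethyl)-5-[5-(trimethylsilyl)furan-3-yl]pent-2-ene-1,5-diol | CC1=C(CC/C(=C/C[C@@H](O)c3coc([Si](C)(C)C)c3)CO)[C@@]2(C)CCCC(C)(C)[C@@H]2CC1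
A1 | alternative 1 | methyl 2-[bis(2,2,2-trifluoroethoxy)phosphoryl]-4-Bic-butanoate | CC1=C(CCC(C(=O)OC)P(=O)(OCC(F)(F)F)OCC(F)(F)F)[C@@]2(C)CCCC(C)(C)[C@@H]2CC1
A2 | alternative 1 | (3R)-3-(tert-butyldimethylsilyloxy)-3-(furan-3-yl)propanal | O=CC[C@@H](O[Si](C)(C)C(C)(C)C)c1ccoc1
A3 | alternative 1 | methyl (2Z,5R)-5-(tert-butyldimethylsilyloxy)-5-(furan-3-yl)-2-(2-Bic-ethyl)pent-2-enoate | CC1=C(CC/C(=C/C[C@@H](O[Si](C)(C)C(C)(C)C)c3ccoc3)C(=O)OC)[C@@]2(C)CCCC(C)(C)[C@@H]2CC1
A4 | alternative 2 | (3E,7E)-1-iodo-4,8,12-trimethyltrideca-3,7,11-triene | CC(C)=CCC/C(C)=C/CC/C(C)=C/CCI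
A5 | alternative 2 | (6R)-6-(furan-3-yl)-3-[(3E,7E)-4,8,12-trimethyltrideca-3,7,11-trien-1-yl]-5,6-dihydro-2H-pyran-2-one | CC(C)=CCC/C(C)=C/CC/C(C)=C/CCC1=CC[C@H](c2ccoc2)OC1=O
A6 | alternative 3 | (6R)-6-(furan-3-yl)-5,6-dihydro-2H-pyran-2-one | O=C1C=CC[C@H](c2ccoc2)O1
A7 | alternative 3 | (6R)-6-(furan-3-yl)-3-iodo-5,6-dihydro-2H-pyran-2-one | O=C1C(I)=CC[C@H](c2ccoc2)O1
A8 | alternative 3 | 9-(2-Bic-ethyl)-9-borabicyclo[3.3.1]nonane | CC1=C(CCB3C4CCCC3CCC4)[C@@]2(C)CCCC(C)(C)[C@@H]2CC1
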